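All runs are simulated with made-up constants; noise was put on by code.

Two questions are put to the new flasks: what share target holds among the products, and how that share moves along the row.

in all of them: catalyst 10 mol%

| flask | starting material | remark | time |
|---|---|---|---|
| birch | 0.17 M | run made earlier |  |
| oak | 0.20 M | run made earlier |  |
| theta | 0.10 M |  | 1.5 h |
| alpha | 0.15 M |  | 1.5 h |
| zeta | 0.25 M |  | 1.5 h |

| run | time / min | target / % | isomer of the product A / % |
|---|---|---|---|
| birch | 12.0 | 23.5 | 0 |
| birch | 25.0 | 37.2 | 1.0 |
| birch | 40.0 | 45.7 | 1.3 |
| birch | 50.0 | 47.8 | 1.1 |
| birch | 60.0 | 48.8 | 1.6 |
| oak | 6.00 | 14.6 | 0.2 |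
| oak | 15.0 | 30.2 | 0.2 |
| oak | 30.0 | 43.6 | 0.7 |
| oak | 50.0 | 49.5 | 0.6 |
| oak | 60.0 | 50.5 | 1.7 |

(each reading ± 0.3 percentage points)

* share of target in all that became target or isomer of the product A or isomer of the product B for theta, alpha, zeta, in this order
* the shape of the row from first to last (falls, then rises / rises, then falls / hardly changes / rises all the way / falls all the way)

- "hardly changes" means that all values lie within two and a half points (for a concentration: within two and a half percent of the largest)

A flat row is the zero of the scale: sister products of one step, formed at a fixed ratio, keep the same share at every time and concentration. Daughters of target behave otherwise: their share grows as target ages. Age needs a clock.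

Oak's first reading shows target at 14.6% after 6.00 min. Read as a first-order loss of starting material, this gives a forward half-life of 28.5 min. Catalyst is charged at 10 mol% of the starting material, so if it stays intact, the first step is pseudo-first-order, with a half-life inverse to the concentration. Birch tests that: its first reading gives 35.4 min, against 33.5 min scaled from oak.

Divide the run time by this scaled half-life and 1.5 h becomes 1.58 half-lives in theta, 2.37 in alpha and 3.95 in zeta; this is the half-life count. Oak's 60.0 min amounts to 2.11.

By then oak's readings of target have levelled. As read, with the scatter of the last interval in it, the slope falls 24.3-fold from the first reading to the last interval, whereas the forward step alone allows 3.81-fold. So oak's target is being lost, backward or onward; the readings do not split the two, though isomer of the product A, at 0.2% and later 1.7%, marks the onward way.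

If that loss needs no catalyst, its pace stays the same while the count grows with the charge. Zeta, at 3.95 against theta's 1.58, then makes its target sooner and leaves it open to that loss for longer. The reckoning here commits to a row falling from theta to zeta, with target still rising at theta's end, and gives no height.

The forecast differs: 49.5%, 50.3% and 51.5%, shape "hardly changes", on the ground that “In parallel paths, the share doesn't depend on conversion”.

The flasks give 75.0%, 73.1% and 70.5%, shape "falls all the way".

    target ⇌ isomer of the product A (K = 0.450, k = 9.10 × 10⁻⁵ s⁻¹)
    isomer of the product A ⇌ isomer of the product B (K = 21.0, k = 0.00390 s⁻¹)
    starting material + catalyst ⇌ target + catalyst, rate k3*[starting material]*[catalyst] forward; the back reaction follows from the equilibrium constant (K = 1.80, k = 0.0240 M⁻¹ s⁻¹)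

Zeta's target stands at 52.0% after 0.750 h, a count of 1.98, close to the 2.11 at which oak's target levelled, and it has dropped to 49.1% at 1.50 h, a count of 3.95. Theta ends at a count of 1.58, its target having risen from 36.2% at 0.750 h to 43.7% at 1.50 h.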